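Ash and elm differ in charge by 0.0480 M of Q and 0.0480 M of J, so the ash flask, once it has made 0.0480 M of X, holds the Q and J that elm started with. What still differs is its past: the X made and the minutes spent.

| flask | Q | J | G | time |
|---|---|---|---|---|
| ash | 0.120 M | 0.300 M | 2.40 × 10⁻⁴ M |  |
| elm | 0.0720 M | 0.252 M | 2.40 × 10⁻⁴ M |  |
| birch | 0.120 M | 0.450 M | 2.40 × 10⁻⁴ M |  |
| alder | 0.120 M | 0.300 M | 7.90 × 10⁻⁵ M | 20 min |

- ash run (time / min: [X] / M): 2.5: 0.0103; 5.0: 0.0193; 7.5: 0.0278; 10: 0.0342; 12: 0.0398; 15: 0.0465; 18: 0.0533; 20: 0.0567
- elm run (time / min: [X] / M): 2.5: 0.0066; 5.0: 0.0136; 7.5: 0.0199; 10: 0.0250; 12: 0.0289; 15: 0.0337; 18: 0.0383; 20: 0.0409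
- birch run (time / min: [X] / M): 2.5: 0.0099; 5.0: 0.0185; 7.5: 0.0259; 10: 0.0336; 12: 0.0377; 15: 0.0441; 18: 0.0497; 20: 0.0532

(scatter of a reading: 4 × 10⁻⁴ M)

- order of the initial rate in [J], near the charge of the ash run, the rate being that where two percent of its Q are X
- order of the initial rate in [Q], near the charge of the ash run, the rate being that where two percent of its Q are X (one fixed amount of X, the same in the runs compared)
- the elm run starts with 0.0480 M less of Q and of J than the ash run, and with no X. Compared where both hold the same amount of Q, once fifteen percent of what the elm run was charged with has turned into X, is the elm run faster, slower or alike (within a tenth)?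
- X in the alder run at 20 min, as a share of the Q charged

- Overall: Q + J -> X, with G as catalyst.
- Constant volume, constant temperature.
- Bound and free are read together.
- "The second partner" is J.
- An order is taken over about fifteen percent of the charge, up and down.

*What is the zero of your scale?*
A flask without memory: at equal [Q] and [J] it has equal rates. So in this same-excess test the elm rate over the ash rate, which I call the memory ratio m, stands at 1.

*What do the readings give?*
The elm slope from 2.5 min to 7.5 min is 0.00266 M min⁻¹. The ash slope from 15 min to 20 min is 0.00204 M min⁻¹. So m reads 1.30, and elm is faster than ash, each slope carrying about 1.13 × 10⁻⁴ M min⁻¹.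

*Those windows are not matched. Why trust that?*
They are not. The ash window holds about 0.0684 M of Q, more than the 0.0587 M of the elm window, so this m reads low.

*What do you carry forward?*
The window centres lie 12.5 min apart, and ln m over that gap gives 0.0212 min⁻¹. This is my memory rate λ, the fraction of working G lost per minute.

*Couldn't accumulated X do this instead of the clock?*
Ash and elm do not part the two. Alder may, since it has a lower [G] than ash, at 0.329 of it.

*Then alder?*
With the rate proportional to [G] and no memory, alder at 20 min equals ash at 6.58 min, which interpolates to 20.6% of the Q charged. With λ, I count working minutes, the time integral of the surviving share e^(−λt). Alder then has 16.3 min, worth 5.36 min at the ash [G]. Ash collects that by 5.69 min, where its readings give 0.0217 M. I commit to 18.1% for alder, and to elm being faster.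

The forecast stood at −0.1 and 0.74 for the orders, faster for elm and 20.3% for alder, “assuming rate proportional to G”.

The flask gives orders of 0.018 in [J] and 0.60 in [Q], elm faster with a ratio of 1.4, and 17.6% for alder, 0.50 percentage points below my figure.

    G + Q → GQ (471.6 M⁻¹ min⁻¹)
    GQ + J → X + G (1878 M⁻¹ min⁻¹)
    G + J → Qe + J (0.07800 M⁻¹ min⁻¹)
    2 Q ⇌ Q2, settled at all times (28.00 M⁻¹)

The elm-over-ash ratio rests on the loss of G to Qe: the simulated run without that step brings it from 1.4 to 1.0, the zero of the scale. At matched contents ash stands just past its last reading and elm between its first two, about 17.5 min apart, and λ over that span reckons 1.45, beside the 1.4 of the flask. For alder, λ reckons 65.4% of the G surviving at 20 min, and the simulated alder run without the loss reaches 21.4%, against 17.6% with it.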